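## Structural features

The target is an achiral hexabrominated diaryl ether: two benzene rings joined only through one oxygen atom. Ring A is fully substituted, with the bridging oxygen on C1, a methoxy group on C2 and bromine on C3 to C6. Ring B carries the bridging oxygen on C1′, a free hydroxyl on C6′, bromine on C3′ and C5′, and hydrogen on C2′ and C4′. There is no stereocentre, so every problem is one of regiochemistry and chemoselectivity. The fragile groups are the six C–Br bonds (no metal-catalysed aryl ether coupling, no aryllithium chemistry, no hydrogenation), the free phenol (oxidation, attack by carbenes or excess halogen) and the methyl ether (strong acids). The real difficulty is the ether bond: its ring A partner is electron-poor and flanked by OMe and Br, and a direct aryl–oxygen coupling would have to pick one site among many C–Br bonds. The key step exploits the fact that C5′ is a C–Br unit lying between C6′ (oxygen-bearing) and C4′ (C–H). It can be delivered as the carbon of dibromocarbene into the silyl enol ether double bond of a five-membered ring that already holds the C6′ oxygen and, next to it, C1′ with the ring A oxygen. The ether bond is therefore made at sp3 carbon before ring B is aromatic, and the C3′ bromine, para to the hydroxyl, is left for a final electrophilic substitution.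

## Logic of the disconnections

**12 ⇒ 11.** The C3′–Br bond is cut. C3′ is para to the C6′ hydroxyl and is the only free ortho or para site of that group, while ring A has no C–H bond at all. The gain is one halogen fewer on ring B and a precursor whose remaining bromine sits exactly where a carbene carbon can place it. The forward step only has to stop after one bromination.

**11 ⇒ 7 + 8 (through 9 and 10).** The C4′–C5′ and C5′–C6′ bonds are cut, which removes the C5′–Br carbon and contracts ring B to a 2,3-dioxygenated cyclopentadiene.
- Reason: a halocarbene inserted into an enol ether double bond ends up next to the oxygen-bearing carbon, which is the C5′/C6′ relationship of the target, and the diene oxidation level lets the expanded ring aromatise by itself.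
- Gain: the substitution pattern of an arene is reduced to the position of two enol ether oxygens on a five-membered ring, and 8 is the only new reagent.
- Demand: the carbene must choose the silyl enol ether double bond over the aryl enol ether double bond, and the base must not deprotonate or isomerise 7.
- Design change: the silyl group in 7 is tert-butyldimethylsilyl, not trimethylsilyl. A trimethylsilyl dienol ether would be cleaved by alkoxide and would not survive handling, and the aryl trimethylsilyl ether formed would be cleaved in the flask to a phenoxide open to excess carbene. The bulkier group keeps 10 masked until fluoride is added.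

**7 ⇒ 6.** The O–Si bond is cut and a proton is returned to C5 of the enone. This leads back to a stable, storable 2-aryloxy enone. The forward step must enolise at the α′ position (not the γ position) and must be run cold, because 1,5-hydrogen shifts would move the double bonds of 7.

**6 ⇒ 2 + 4 (through 5).** The bond between the ring A oxygen and the future C1′ is cut, and the C1′=C2′ double bond is traced back to the second epoxide C–O bond and a C–H bond. The ether bond is thus formed by SN2 attack at an sp3 carbon α to a carbonyl group, with no aryl halide partner, and the two pieces are small. The demand is that the hindered, weakly nucleophilic phenoxide of 2 opens 4 at the α-carbon and that 5 then loses water.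

**4 ⇒ 3.** Both epoxide C–O bonds are cut, which leaves a commercial enone. The forward step is a nucleophilic epoxidation of an electron-poor alkene and needs only low temperature, since 4 is base-sensitive.

**2 ⇒ 1.** Four C–Br bonds are cut. All four free positions of 1 are ortho or para to one of the two oxygen substituents, so exhaustive bromination gives a single compound. The demand is to force the fourth, hindered position without cleaving the methyl ether.

## Other disconnections considered

**Alternative 1:**
- Cut: both bonds from the ring A oxygens to C1′ and C6′ at once. Ring A comes from tetrabromo-1,2-benzoquinone A1 and ring B from 1-(trimethylsilyloxy)cyclohexene A2.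
- Forward step: A1 would act as an electron-poor 4π heterodiene (O=C–C=O) and add across the enol ether double bond of A2 in an inverse-electron-demand hetero-Diels–Alder reaction. Both C–O bonds form on one face, so the silyl ketal A3 is cis-fused, and rearomatisation of ring A drives the addition.
- In favour: the ring A bromines are in place from the start, the six carbons of ring B are present, and the C–O bonds are made by a strongly driven cycloaddition.
- Against: A3 has ring B at the oxidation level of a cyclohexanone. After the key step the ketal must be opened at C6′, and the freed ring A phenol must be methylated in competition with reclosure to the hemiketal. Four hydrogens must then be removed from ring B and two bromines placed at C3′ and C5′. A1 is also an oxidant that could dehydrogenate A2 or react through carbon.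
- Comparison:
  - Structure: both plans bind the ring A oxygen to a non-aromatic carbon of the future ring B. The alternative is the better one for that bond, since it needs neither a hindered phenoxide nor a labile diene.
  - Mechanism: it replaces carbene chemistry by a pericyclic step, but shifts the burden to a late double dehydrogenation beside a free phenol.
  - Step economy: it is longer, about seven steps against six, because the chosen plan delivers ring B aromatic and already brominated at C5′.

**Alternative 2:**
- Cut: ring B is cut at C1′–C2′ and C5′–C6′. 3,5-Dibromo-2-pyrone A4 supplies C2′ to C5′ with both bromines. The bis(trimethylsilyl) ketene acetal A5, reachable from 2 in two steps, supplies C6′ and C1′ with both oxygens.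
- Forward step: a [4+2] cycloaddition in which the nucleophilic CH(OAr) carbon of A5 bonds to C6 of A4 and the acetal carbon to C3. The bridged lactone would then lose CO2 by a retro-[4+2] step, and the cyclohexadiene would lose trimethylsilanol, the only 1,2-elimination open to it, to give the silylated phenol A6.
- In favour: A6 is one desilylation from 12. Both ring B bromines come with A4, so no late bromination is needed and their positions are fixed by the pyrone. The polarity of the two partners matches the required regiochemistry.
- Against: the reacting carbon of A5 sits next to a very bulky, electron-poor aryloxy group, which lowers its nucleophilicity. A5 is moisture-sensitive and would have to survive the heating needed for cycloaddition and CO2 loss. A4 reacts with donor dienophiles only sluggishly.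
- Comparison:
  - Structure: the alternative is the better one, because it is convergent and carries the full halogen pattern.
  - Step economy: it is also the better one, about four steps from 2 against six.
  - Mechanism: it rests on a thermal cycloaddition of a hindered, labile dienophile, while the chosen plan rests on a fast low-temperature carbene addition to a labile diene. The two risks are of similar size and neither is secured by a close model, so the two plans are judged equal on this point.

**Alternative 3:**
- Cut: ring B is cut at C1′–C2′ and C4′–C5′ into the aryloxy ketone A7, 1-(2,3,4,5-tetrabromo-6-methoxyphenoxy)propan-2-one, and bromomalonaldehyde A8.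
- Forward step: a base-mediated double aldol condensation of the CH2(OAr) and CH3 carbons of A7 with the two formyl groups of A8, followed by tautomerisation. It would give 4-bromo-2-(2,3,4,5-tetrabromo-6-methoxyphenoxy)phenol A9, with the C3′ bromine in place. One bromination at C5′, the only free ortho or para site of the hydroxyl, would finish the synthesis.
- In favour: A7 is one alkylation away from 2, every intermediate is stable, and the end game equals that of the chosen plan (one directed bromination).
- Against: this phenol synthesis is secure for malonaldehydes with a strongly electron-withdrawing 2-substituent. Under base A8 is a poorly electrophilic enolate that can also lose bromide. The enolate of A7 could displace that bromide through oxygen after the first aldol step and end in a furan (Feist–Benary-type path). A7 carries a good aryloxide leaving group α to the carbonyl.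
- Comparison:
  - Structure and step economy: the alternative is the better one, with about four steps and no sensitive intermediate.
  - Mechanism: it depends on a polar condensation with several plausible diversions. The chosen plan depends on two reaction types, carbene addition to an enol ether and opening of the halocyclopropane, that are individually well behaved.

Key step: step 5

Remark: the target is achiral. Compounds 4, 5 and 9 are racemic, their stereocentres do not reach the target, and one enantiomer is drawn in each SMILES. Ring B atoms are numbered with primes as in the target throughout.

## Route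

Step 1
Reactants: 1 guaiacol (2-methoxyphenol)
Product: 2 3,4,5,6-tetrabromo-2-methoxyphenol (tetrabromoguaiacol)
Conditions: Br2 (4.5 equiv), FeBr3 (0.05 equiv), CHCl3–AcOH, 20 → 60 °C; aq. NaHSO3
Reagents that add atoms: bromine, BrBr
Why: Exhaustive electrophilic aromatic bromination; every free position of 1 is ortho or para to OH or OMe, three react unaided and the Lewis acid drives the last, hindered position between OMe and Br, while the bisulfite wash returns any over-brominated dienone to the phenol.

Step 2
Reactants: 3 cyclopent-2-en-1-one
Product: 4 6-oxabicyclo[3.1.0]hexan-2-one (2,3-epoxycyclopentan-1-one; racemic, cis-fused)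
Conditions: 30% aq. H2O2, NaOH (cat.), MeOH, 0 °C
Reagents that add atoms: hydrogen peroxide, OO
Why: Weitz–Scheffer nucleophilic epoxidation: conjugate addition of hydroperoxide and closure of the enolate onto oxygen; the ring fusion can only be cis and the product is racemic.

Step 3
Reactants: 2 3,4,5,6-tetrabromo-2-methoxyphenol, 4 6-oxabicyclo[3.1.0]hexan-2-one
Product: 6 2-(2,3,4,5-tetrabromo-6-methoxyphenoxy)cyclopent-2-en-1-one, via trans-hydroxy ketone 5 (not isolated)
Conditions: Cs2CO3 (0.2 equiv), DMF, 50 °C; then TsOH·H2O (cat.), PhMe, 80 °C
Reagents that add atoms: none
Why: Opening of an α,β-epoxy ketone by a heteroatom nucleophile followed by dehydration, the known route to 2-heteroatom-substituted enones: the phenoxide of 2 attacks C2 of 4 in an SN2 step accelerated by the adjacent carbonyl group, with inversion, to give trans 5, whose β-hydroxyl is then lost by E1cB elimination, completed under acid catalysis; the base stays catalytic because 2 is acidic enough to protonate the alkoxide and carry the chain.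

Step 4
Reactants: 6 2-(2,3,4,5-tetrabromo-6-methoxyphenoxy)cyclopent-2-en-1-one
Product: 7 tert-butyl(dimethyl){[5-(2,3,4,5-tetrabromo-6-methoxyphenoxy)cyclopenta-1,4-dien-1-yl]oxy}silane, i.e. 3-(aryloxy)-2-(tert-butyldimethylsilyloxy)cyclopenta-1,3-diene
Conditions: TBSOTf (1.1 equiv), Et3N (1.5 equiv), CH2Cl2, −78 → −30 °C; cold pentane/aq. NaHCO3 work-up; used at once, kept below 0 °C
Reagents that add atoms: tert-butyldimethylsilyl trifluoromethanesulfonate, CC(C)(C)[Si](C)(C)OS(=O)(=O)C(F)(F)F
Why: Soft enolisation of an enone: O-silylation gives a siloxyallyl cation whose α′ protons at C5 are removed by the amine faster than the vinylogous γ protons at C4, which leads to the cross-conjugated 2-silyloxy diene, the standard access to 2-silyloxycyclopentadienes from cyclopent-2-enones.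

Step 5
Reactants: 7 3-(aryloxy)-2-(tert-butyldimethylsilyloxy)cyclopenta-1,3-diene, 8 bromoform
Product: 11 2-bromo-6-(2,3,4,5-tetrabromo-6-methoxyphenoxy)phenol, via dibromocyclopropane adduct 9 (not isolated), via aryl silyl ether 10 (not isolated)
Conditions: 8 (4 equiv), KOtBu (3 equiv, added in portions), PhMe–pentane, −40 → 0 °C, then rt; Bu4NF, THF, 0 °C; aq. NH4Cl
Reagents that add atoms: none
Why: KOtBu deprotonates 8 and the tribromomethyl anion loses bromide to singlet dibromocarbene, an electrophile that adds in a concerted [2+1] cheletropic step to the more electron-rich double bond of 7, the silyl enol ether between the carbons that become C4′ and C6′, to give the cis-fused adduct 9; the closest known reactions are the dihalocarbene ring expansion of cyclopentadienes and indenes to haloarenes and that of cyclic silyl enol ethers to 2-haloenones. The three-membered ring thus closes by cycloaddition and is then cleaved at its internal bond: ring B arises by disrotatory two-electron electrocyclic opening of the cyclopropane with departure of the endo bromide, the only mode that turns the ring bonds inward and gives a six-membered cation. The ionisation is pushed by the silyloxy oxygen and by the neighbouring aryl enol ether double bond, so the cation is an O-silylated arenium ion with an sp3 CH2 at C3′; loss of that proton to the base gives the aromatic silyl ether 10, in which the C4′–C5′ and C5′–C6′ bonds are made and bromine sits on C5′. Fluoride then frees phenol 11. The two stereocentres of 9 are cis by ring fusion, racemic, and vanish on aromatisation, so no stereocontrol is needed. The selectivity needed is for the silyl enol ether over the aryl enol ether double bond: silyloxy is the stronger donor, whereas the aryloxy oxygen is attached to a twisted, electron-poor, doubly ortho-substituted ring that makes its alkene less nucleophilic and more shielded. The diene must also not be deprotonated or isomerised: 8 is more acidic than the ring CH2 and is kept in excess over the base, which is added in portions in the cold, and the tert-butyldimethylsilyl ether resists alkoxide cleavage and keeps the new phenol masked from excess carbene.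

Step 6
Reactants: 11 2-bromo-6-(2,3,4,5-tetrabromo-6-methoxyphenoxy)phenol
Product: 12 2,4-dibromo-6-(2,3,4,5-tetrabromo-6-methoxyphenoxy)phenol (target)
Conditions: Br2 (1.0 equiv), CH2Cl2, −20 → 0 °C; aq. Na2S2O3
Reagents that add atoms: bromine, BrBr
Why: Electrophilic aromatic bromination directed by the free hydroxyl group: both ortho positions are occupied (Br at C5′, aryloxy at C1′), so the para position C3′ is the only activated site, and ring A has no free position.

## Compound list

1 | guaiacol (2-methoxyphenol) | COc1ccccc1O | starting material
2 | 3,4,5,6-tetrabromo-2-methoxyphenol | COc1c(O)c(Br)c(Br)c(Br)c1Br | intermediate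
3 | cyclopent-2-en-1-one | O=C1C=CCC1 | starting material
4 | 6-oxabicyclo[3.1.0]hexan-2-one (racemic, cis-fused; one enantiomer drawn) | O=C1CC[C@H]2O[C@@H]12 | intermediate
5 | trans-3-hydroxy-2-(2,3,4,5-tetrabromo-6-methoxyphenoxy)cyclopentan-1-one (racemic; one enantiomer drawn) | O=C1CC[C@@H](O)[C@@H]1Oc1c(OC)c(Br)c(Br)c(Br)c1Br | intermediate
6 | 2-(2,3,4,5-tetrabromo-6-methoxyphenoxy)cyclopent-2-en-1-one | COc1c(Br)c(Br)c(Br)c(Br)c1OC1=CCCC1=O | intermediate
7 | tert-butyl(dimethyl){[5-(2,3,4,5-tetrabromo-6-methoxyphenoxy)cyclopenta-1,4-dien-1-yl]oxy}silane | COc1c(Br)c(Br)c(Br)c(Br)c1OC1=CCC=C1O[Si](C)(C)C(C)(C)C | intermediate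
8 | bromoform | BrC(Br)Br | starting material
9 | tert-butyl{[6,6-dibromo-2-(2,3,4,5-tetrabromo-6-methoxyphenoxy)bicyclo[3.1.0]hex-2-en-1-yl]oxy}dimethylsilane (racemic, cis-fused; one enantiomer drawn) | COc1c(Br)c(Br)c(Br)c(Br)c1OC1=CC[C@@H]2C(Br)(Br)[C@]12O[Si](C)(C)C(C)(C)C | intermediate
10 | [2-bromo-6-(2,3,4,5-tetrabromo-6-methoxyphenoxy)phenoxy](tert-butyl)dimethylsilane | COc1c(Br)c(Br)c(Br)c(Br)c1Oc1cccc(Br)c1O[Si](C)(C)C(C)(C)C | intermediate
11 | 2-bromo-6-(2,3,4,5-tetrabromo-6-methoxyphenoxy)phenol | COc1c(Br)c(Br)c(Br)c(Br)c1Oc1cccc(Br)c1O | intermediate
12 | 2,4-dibromo-6-(2,3,4,5-tetrabromo-6-methoxyphenoxy)phenol | COc1c(Br)c(Br)c(Br)c(Br)c1Oc1cc(Br)cc(Br)c1O | target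

## Step count and least certain steps

Total step count: 6. Longest linear sequence: 5 steps (3 → 4 → 6 → 7 → 11 → 12; the branch 1 → 2 joins at step 3).

**Step 5 (key step).**
- What may go wrong: deprotonation of the doubly allylic CH2 of 7 by the alkoxide, after which the cyclopentadienide would take up the carbene without positional control; competing cyclopropanation of the aryl enol ether double bond; a 1,5-hydrogen shift in 7 before the carbene arrives.
- Fallback: ring B is taken from a six-membered precursor and the carbene is given up. It sets out from 2 and comes back to the route at 12. Phenol 2 is combined, under the conditions of step 3, with 7-oxabicyclo[4.1.0]heptan-2-one F1 (made from cyclohex-2-en-1-one as in step 2) to give 2-(2,3,4,5-tetrabromo-6-methoxyphenoxy)cyclohex-2-en-1-one F2. Dehydrogenation (DDQ, TsOH cat., dioxane, reflux, or I2 cat. in DMSO at 100 °C) should give 2-(2,3,4,5-tetrabromo-6-methoxyphenoxy)phenol F3. Two equivalents of Br2 in CH2Cl2 should then brominate the para and the free ortho position of the hydroxyl and deliver 12.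

**Step 3.**
- What may go wrong: slow opening of the epoxide by the hindered, weakly nucleophilic phenoxide, so that base-induced isomerisation or oligomerisation of 4 takes over; incomplete dehydration.
- Fallback: the ether bond is made by displacement on an α-halo ketone and the double bond is introduced afterwards. It sets out from 2 and comes back at 6. O-Alkylation of 2 with 2-chlorocyclopentanone (K2CO3, NaI cat., acetone, reflux) should give 2-(2,3,4,5-tetrabromo-6-methoxyphenoxy)cyclopentan-1-one F4. Thermodynamic enol silylation towards the oxygen-bearing carbon (Me3SiCl, NaI, Et3N, MeCN) should give trimethyl{[2-(2,3,4,5-tetrabromo-6-methoxyphenoxy)cyclopent-1-en-1-yl]oxy}silane F5. Saegusa–Ito oxidation with stoichiometric Pd(OAc)2 in MeCN at room temperature should give 6; the divalent palladium salt is used without phosphine so that the zerovalent palladium formed does not insert into the C–Br bonds.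

**Step 4.**
- What may go wrong: enolisation at the γ position, or 1,5-hydrogen shift and Diels–Alder dimerisation of the diene during work-up, which would put the silyl enol ether double bond in the wrong place for step 5.
- Fallback: the ring expansion is run on a simple, stable silyl enol ether and the missing unsaturation is added after it. It sets out from 2 and comes back at 11. Ketone F4 of the preceding fallback, 2-(2,3,4,5-tetrabromo-6-methoxyphenoxy)cyclopentan-1-one F4, is silylated under kinetic control on the side away from the aryloxy group (LiN(iPr)2, Me3SiCl, THF, −78 °C) to give trimethyl{[5-(2,3,4,5-tetrabromo-6-methoxyphenoxy)cyclopent-1-en-1-yl]oxy}silane F6. Dibromocarbene ring expansion in one operation (CHBr3, KOtBu, pentane, −20 °C, then warming in PhMe) should give 2-bromo-6-(2,3,4,5-tetrabromo-6-methoxyphenoxy)cyclohex-2-en-1-one F7. Dehydrogenation with DDQ (TsOH cat., dioxane, reflux) and tautomerisation should lead to 11.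

## Further compounds

F1 | step 5 | 7-oxabicyclo[4.1.0]heptan-2-one (racemic, cis-fused; one enantiomer drawn) | O=C1CCC[C@H]2O[C@@H]12
F2 | step 5 | 2-(2,3,4,5-tetrabromo-6-methoxyphenoxy)cyclohex-2-en-1-one | COc1c(Br)c(Br)c(Br)c(Br)c1OC1=CCCCC1=O
F3 | step 5 | 2-(2,3,4,5-tetrabromo-6-methoxyphenoxy)phenol | COc1c(Br)c(Br)c(Br)c(Br)c1Oc1ccccc1O
F4 | step 3 | 2-(2,3,4,5-tetrabromo-6-methoxyphenoxy)cyclopentan-1-one (racemic; one enantiomer drawn) | COc1c(Br)c(Br)c(Br)c(Br)c1O[C@H]1CCCC1=O
F5 | step 3 | trimethyl{[2-(2,3,4,5-tetrabromo-6-methoxyphenoxy)cyclopent-1-en-1-yl]oxy}silane | COc1c(Br)c(Br)c(Br)c(Br)c1OC1=C(O[Si](C)(C)C)CCC1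
F6 | step 4 | trimethyl{[5-(2,3,4,5-tetrabromo-6-methoxyphenoxy)cyclopent-1-en-1-yl]oxy}silane (racemic; one enantiomer drawn) | COc1c(Br)c(Br)c(Br)c(Br)c1O[C@H]1CCC=C1O[Si](C)(C)C
F7 | step 4 | 2-bromo-6-(2,3,4,5-tetrabromo-6-methoxyphenoxy)cyclohex-2-en-1-one (racemic; one enantiomer drawn) | COc1c(Br)c(Br)c(Br)c(Br)c1O[C@H]1CCC=C(Br)C1=O
A1 | alternative 1 | 3,4,5,6-tetrabromocyclohexa-3,5-diene-1,2-dione (o-bromanil) | O=C1C(=O)C(Br)=C(Br)C(Br)=C1Br
A2 | alternative 1 | 1-(trimethylsilyloxy)cyclohexene | C[Si](C)(C)OC1=CCCCC1
A3 | alternative 1 | cis-6,7,8,9-tetrabromo-4a-(trimethylsilyloxy)-1,2,3,4,4a,10a-hexahydrodibenzo[b,e][1,4]dioxine (racemic; one enantiomer drawn) | C[Si](C)(C)O[C@]12CCCC[C@H]1Oc1c(Br)c(Br)c(Br)c(Br)c1O2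
A4 | alternative 2 | 3,5-dibromo-2H-pyran-2-one | O=C1OC=C(Br)C=C1Br
A5 | alternative 2 | 1,1-bis(trimethylsilyloxy)-2-(2,3,4,5-tetrabromo-6-methoxyphenoxy)ethene | COc1c(Br)c(Br)c(Br)c(Br)c1OC=C(O[Si](C)(C)C)O[Si](C)(C)C
A6 | alternative 2 | [2,4-dibromo-6-(2,3,4,5-tetrabromo-6-methoxyphenoxy)phenoxy]trimethylsilane | COc1c(Br)c(Br)c(Br)c(Br)c1Oc1cc(Br)cc(Br)c1O[Si](C)(C)C
A7 | alternative 3 | 1-(2,3,4,5-tetrabromo-6-methoxyphenoxy)propan-2-one | COc1c(Br)c(Br)c(Br)c(Br)c1OCC(C)=O
A8 | alternative 3 | 2-bromopropanedial (bromomalonaldehyde) | O=CC(Br)C=O
A9 | alternative 3 | 4-bromo-2-(2,3,4,5-tetrabromo-6-methoxyphenoxy)phenol | COc1c(Br)c(Br)c(Br)c(Br)c1Oc1cc(Br)ccc1O
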